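| setting | summer | dusk | flask |
|---|---|---|---|
| L | 0.070 M | 0.28 M | 0.14 M |
| G | 42 mM (held) | 42 mM (held) | 42 mM (held) |
| remark | run made earlier | run made earlier |  |
| time |  |  | 5.0 min |

| run | time / min | X / % | L / % |
|---|---|---|---|
| summer | 0.417 | 19.5 | 77.8 |
| summer | 0.833 | 33.7 | 54.1 |
| summer | 1.33 | 41.6 | 31.9 |
| summer | 2.50 | 30.9 | 7.1 |
| summer | 5.00 | 5.7 | 0 |
| dusk | 0.417 | 10.1 | 91.9 |
| dusk | 0.833 | 18.4 | 75.4 |
| dusk | 1.33 | 24.0 | 60.7 |
| dusk | 2.50 | 28.5 | 33.4 |
| dusk | 5.00 | 13.5 | 2.5 |

(each reading ± 1 percentage point)

1. when, up to 5.0 min, the flask holds most X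
2. the amount of X, in percent of the L charged, at that time
3. earliest time at which at least nineteen twentieths of that best amount are there, in min
4. latest time at which they still are, in min

- at the start none of G is in solution

At early times X stands close to the L lost: in the summer run, 19.5% against 22.2% at 0.417 min. So I treat each flask as L → X → loss, with first-order constants kL and kX. In that series the peak share of X is r to the power one over one minus r, where r is kL/kX.

Which readings must you know well? One standard deviation on the small summer reading at 5.00 min shifts kX by 0.0702 /min. The same scatter on the dusk L at 2.50 min shifts kL by 0.0144 /min, which is less. So I read the summer tail with the most care.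

Read plainly, that tail gives kX = 0.676 /min. But the 7.1% of L left at 2.50 min still feeds X. Put it back, counting it as X, and you get 0.759 /min.

L decays at 1.15 /min in summer and 0.486 /min in dusk. The flask's charge is their geometric mean, so I take 0.747 /min for it. Its selectivity factor r, the ratio kL/kX, is then 0.985, and my peak is 36.5%. The rule gives 44.6% for summer, whose highest reading is 41.6%. For dusk it gives 29.0%, whose highest reading is 28.5%.

The forecast reasons that "X peaks where formation equals loss". It puts the peak at 1.7 min (1.5 min to 1.9 min) with 37.5% (35.5% to 39%). Its band runs from 1.32 min to 2.2 min. Its height differs from mine, standing 1.00 percentage point higher.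

The flask peaks at 1.76 min with 36.6%, and its band runs from 1.33 min to 2.24 min.

    G ⇌ Q, rate k1*(csat - [Q]) (kL = 0.0410 /s)
    2 Q → J (k = 0.630 /M/s)
    X → D (k = 0.0130 /s)
    L + Q → X (k = 1.00 /M/s)

My r for this flask was 0.985. The peak I drew from it, 36.5%, stands against the 36.6% the flask holds. Now take a neighbour, the same flask with 0.035 M of L, half the summer charge. No run gives its kL, so carry over the summer constant. Then r = 1.52 and the peak is 44.6%. The neighbour flask reaches 44.7%.

All runs stem from a simulated flask for an exercise, noise included.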